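## The problem

The target is a cembranolide: a 14-membered carbocycle (C1–C14) bridged between C10 and C12 by a butenolide (C10–O–C20(=O), with C11=C12 inside the lactone). This gives a 15-oxabicyclo[11.2.1]hexadecane carrying isopropyl on C1 and methyl groups on C4 and C8. Three of its four stereocentres are tertiary allylic carbinols (C1 S, C4 R, C8 S), set 1,4 and 1,5 apart across the E-disubstituted alkenes C2=C3 and C6=C7; the fourth is the lactone carbinol C10 (R). In so flexible a ring none of these centres can be trusted to relay its configuration to another, so each needs its own controller, an enzyme pocket or a chiral reagent. The tertiary allylic alcohols ionise, transpose or dehydrate with acid, and the 1,4- and 1,5-diol arrays can close transannular ethers. The butenolide is a Michael acceptor whose C10–H is removed by base, which would erase C10. The structure does offer one opening. Without the oxygens on C1, C8, C10 and C20 the skeleton is a regular head-to-tail tetraprenyl chain closed between C1 and C2, and the C2=C3/C4–OH unit is the allyl cation C2–C3–C4 quenched by water. That is the product pattern of a cembratrienol-type diterpene cyclase acting on geranylgeranyl diphosphate. The missing oxygens then sit at or beside the two trisubstituted alkenes that such a cyclase leaves behind (C7=C8 and C11=C12) and at the allylic methine C1.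

## Retrosynthesis

The last bond made is the C6=C7 π bond, and before it C7–Se. Target 17 is the syn-elimination product of selenoxide 16, formed from hydroxy selenide 15, which arises by opening the 7S,8S-epoxide 14 at C7. A singlet-oxygen ene reaction of a C7=C8 alkene would give the same allylic alcohol in one step, but it divides between C6–H and C19–H and between the two faces. The selenium route asks only for attack at the less substituted epoxide carbon and elimination away from C8, and both are enforced because C8 is fully substituted. The C8 configuration is thereby moved back to the epoxidation.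

Cutting the C1–O bond of 14 leads to epoxide 13. The C1 hydroxyl is placed at this point because 13 is the one intermediate in which C2=C3 is the only alkene able to undergo an ene reaction and C1–H its only allylic hydrogen. C7=C8 is masked as the epoxide and C11=C12 is conjugated to the lactone. An earlier oxidation would attack the trisubstituted alkenes, a later one the C5 methylene next to C6=C7. The forward reaction must replace hydrogen by oxygen with retention.

Removing the epoxide oxygen of 13 gives hydroxy-olide 12. The epoxidation must come after the butenolide, since only then is C7=C8 the single electron-rich trisubstituted alkene. A chiral dioxirane is asked to choose the face, because the ring itself offers no reliable bias.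

The lactone of 12 is opened to the (11Z)-ene-1,4-diol 9, so that C10–O is never broken, and the C20–O bond of 9 is cut back to the methyl group of diol 6. Selenium dioxide would choose the ring methylene C13 trans to C10, and singlet oxygen cannot tell C11=C12 from C7=C8. The C10 alkoxide, held cis to C20 across the alkene, is the one handle that singles out this methyl group. Compound 6 carries only two oxygens, and the forward step must metalate C20 and nothing else.

The C10–O bond of 6 is cut to trienol 5. This first oxidation also breaks the near-equivalence of the two trisubstituted alkenes and supplies the directing group for C20. It is entrusted to an engineered P450 hydroxylase, a reaction type known on this ring system, and it sets 10R for the rest of the route.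

Trienol 5 is cut at C1–C2 and C4–O to geranylgeranyl diphosphate 4. No small reagent can tell the four trisubstituted alkenes of 4 apart or fold the chain. A cyclase does both, and in one step it supplies the ring, C1, C4 and three E-alkenes from an achiral precursor. The price is that the enzyme for this stereoisomer has still to be found.

Diphosphate 4 comes from geranylgeranyl chloride 2 and the diphosphate salt 3, and 2 from commercial geranylgeraniol 1, by two routine steps.

## Roads not taken

Alternative 1: lithiation–borylation at C1. The cut is at C1–C14 and C1–O of an open chain. The S-configured secondary allylic carbamate A1 (C1–C10, with C4 and C8 already present as silyl ethers) is lithiated at C1–H with s-BuLi/TMEDA. The lithio carbamate captures pinacol boronic ester A2 (C11–C14), and 1,2-migration followed by H2O2/NaOH gives the tertiary allylic alcohol A3.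
- Merits: the hardest centre, the isopropyl-bearing carbinol C1, is made stereospecifically from a secondary carbamate of known configuration, with reagents that exist today. In this respect it is better than the chosen plan, which must oxidise a hindered C–H bond late (step 8) and needs an enzyme not yet in hand.
- Weak points: the allylic lithio carbamate can be borylated at its γ terminus (C3); migration to a centre carrying isopropyl is slow; A1, with two tertiary silyl ether centres, is itself a multi-step asymmetric synthesis. A3 is still acyclic, so the macrocycle, C10 and the butenolide all lie ahead.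
- Comparison: the chosen plan sets against this a single operation that closes the ring and sets C1–H, C4 and three alkenes from a purchased C20 alcohol, and a route about half as long.

Alternative 2: silylfuran photooxygenation. The cut is at the C20 carbonyl and the C10–O bond of the lactone. Singlet oxygen adds across the α-carbons of the C20-silylated furanophane A4, and fragmentation of the endoperoxide gives the γ-hydroxybutenolide A5.
- Merits: silicon dictates which carbon becomes the carbonyl, free tertiary alcohols are tolerated and no base is needed. As a way to the butenolide this is more reliable than steps 5 and 6 of the chosen plan, which depend on a directed metalation.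
- Weak points: A5 carries C10 as a hemiketal of both configurations, so a later reduction must set 10R with no nearby control element. A4 already contains the macrocycle and C1, C4 and C8, so this road leaves their construction unsolved.
- Comparison: the chosen plan sets against this a C10 configuration fixed once by the hydroxylase of step 4 and never touched, and a carbocycle supplied by the key step.

Alternative 3: sulfone ring contraction. The cut is at C2=C3. The 15-membered sulfone A6, with sulfur between C2 and C3, is halogenated in situ (KOH on alumina, CBr2F2), closes to the episulfone and loses SO2 to give the 14-membered dienyne A7.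
- Merits: the ring is first closed by C–S bond formation, which is easier than C–C macrocyclisation. The alkene flanked by two fully substituted carbinol carbons is made where olefination or metathesis would struggle. All four stereocentres of A7 come from known asymmetric reactions, so no enzyme has to be found; in certainty of the individual steps this road is ahead.
- Weak points: both α-carbons are neopentyl-like, and each α-sulfonyl carbanion has a silyloxy group in the β position, so β-elimination of silanolate competes with episulfone formation. The 2E geometry is not assured in a ring of this size. The butenolide must still be built from the alkyne.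
- Comparison: the chosen plan sets against this its brevity and the fact that the 2E alkene and C4 come out of the cyclisation together.

Key step: step 3

Remark: cembrane numbering is used throughout (C15–C17 isopropyl on C1; C18, C19 and C20 on C4, C8 and C12). The descriptor at C1 changes from R to S on hydroxylation with retention, and that of C11=C12 from E to Z once C20 carries oxygen, without any change in geometry. The enzyme steps are written for isolated enzymes with cofactor recycling; an engineered host would serve equally.

## Route

Step 1
Reactants: 1 geranylgeraniol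
Product: 2 geranylgeranyl chloride
Conditions: NCS, Me2S, CH2Cl2, −40 → 0 °C
Reagents that add atoms: N-chlorosuccinimide, O=C1CCC(=O)N1Cl
Why: Corey–Kim chlorination: chloride displaces the alkoxysulfonium group at the primary allylic carbon by SN2, without allylic transposition or loss of the 2E geometry; the labile chloride is used crude.

Step 2
Reactants: 2 geranylgeranyl chloride; 3 tris(tetrabutylammonium) hydrogen diphosphate
Product: 4 geranylgeranyl diphosphate, trisammonium salt
Conditions: MeCN, rt; then cation exchange (sulfonic acid resin, NH4+ form), NH4HCO3 (25 mM) in i-PrOH–H2O; lyophilise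
Reagents that add atoms: ammonium hydrogen carbonate, [NH4+].OC([O-])=O
Why: SN2 displacement of the allylic chloride by the diphosphate anion, the standard preparation of prenyl diphosphates; ion exchange gives the water-soluble ammonium salt used as cyclase substrate.

Step 3
Reactants: 4 geranylgeranyl diphosphate, trisammonium salt
Product: 5 (1R,2E,4R,7E,11E)-cembra-2,7,11-trien-4-ol
Conditions: recombinant cembratrienol synthase-type diterpene cyclase (selected for the 1R,4R product), MgCl2, Tris–HCl pH 7.5, dithiothreitol, 30 °C, n-pentane overlay
Reagents that add atoms: water, O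
Why: Proposed new method: no characterised cyclase is known to release the 1R,4R stereoisomer, so the step rests on mechanistic analogy; the closest known reaction type is the conversion of geranylgeranyl diphosphate into cembra-2,7,11-trien-4-ols by plant cembratrienol synthases, whose cation cascade is taken over unchanged. MgCl2-assisted ionisation of the diphosphate gives the C2–C3–C4 allyl cation, and the distal C1=C15 alkene attacks C2 through C1. This closes the 14-membered ring by C1–C2 bond formation (1,14-closure of the chain, through the inner alkene carbon, so that the new cationic centre C15 stays outside the ring). A 1,3-hydride shift from C2 to C15 regenerates the allyl cation, and water adds at C4 to give the C4–O bond and the 2E alkene. C1 is set by the face of the C1=C15 alkene that the folded chain presents to C2, and C4 by the face of the cation on which the active site holds the water molecule; the substrate is achiral, so the active-site contour is the only control element for both. The step needs one chain fold, water capture at C4 in preference to C2 or C15, and no early proton loss to cembrene-type hydrocarbons; known enzymes of this family secure the last two, and the fold for 1R,4R is to be found by mining the cyclases of the producing plant or by reshaping the active site of a known cembratrienol synthase. The 6E and 10E alkenes of 4 are spectators and become the 7E and 11E alkenes of 5.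

Step 4
Reactants: 5 (1R,2E,4R,7E,11E)-cembra-2,7,11-trien-4-ol
Product: 6 (1R,2E,4R,7E,10R,11E)-cembra-2,7,11-triene-4,10-diol
Conditions: cytochrome P450 BM3 (CYP102A1) variant selected for C10, air, NADP+ (cat.), D-glucose, glucose dehydrogenase, KH2PO4/K2HPO4 buffer pH 7.5, 2% DMSO, 25 °C
Reagents that add atoms: dioxygen, O=O
Why: Enzymatic allylic C–H hydroxylation by hydrogen abstraction and oxygen rebound: engineered variants of this hydroxylase are known to oxidise the closely related cembra-2,7,11-triene-4,6-diols at allylic C9 or C10, or at C7=C8, depending on the active-site mutations, so a variant panel is screened for C10. The 10R configuration is set by the enzyme pocket, not by the substrate.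

Step 5
Reactants: 6 (1R,2E,4R,7E,10R,11E)-cembra-2,7,11-triene-4,10-diol
Product: 9 (1R,2E,4R,7E,10R,11Z)-cembra-2,7,11-triene-4,10,20-triol, via C20-lithio dilithium dialkoxide 7 (not isolated), via C20 dimethyl boronate 8 (not isolated)
Conditions: n-BuLi (4 equiv), TMEDA, hexane–Et2O, 0 °C → rt; B(OMe)3, −78 → 0 °C; then H2O2, NaOH, THF–H2O, 0 °C
Reagents that add atoms: hydrogen peroxide, OO
Why: Alkoxide-directed allylic lithiation, known for 3-methylbut-2-en-1-ol-type alkoxides: the lithium alkoxide on C10 delivers the base to the methyl group held cis to it across C11=C12 (C20). The allyllithium is borylated at its primary terminus, and oxidation of the C–B bond keeps the position and geometry of the alkene; no stereocentre is formed.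

Step 6
Reactants: 9 (1R,2E,4R,7E,10R,11Z)-cembra-2,7,11-triene-4,10,20-triol
Product: 12 (1R,2E,4R,7E,10R,11Z)-4-hydroxycembra-2,7,11-trien-20,10-olide, via hydroxy enal 10 (not isolated), via lactol 11 (not isolated)
Conditions: TEMPO (0.2 equiv), PhI(OAc)2 (2.5 equiv), NaHCO3, CH2Cl2, rt
Reagents that add atoms: none
Why: Oxoammonium-mediated oxidative lactonisation of a (Z)-2-ene-1,4-diol: the primary allylic alcohol is oxidised first, the enal is trapped by the cis C10 hydroxyl as the lactol, and the lactol is oxidised to the butenolide. The C10–O bond is never broken, so 10R is kept, and the tertiary C4 alcohol cannot be oxidised.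

Step 7
Reactants: 12 (1R,2E,4R,7E,10R,11Z)-4-hydroxycembra-2,7,11-trien-20,10-olide
Product: 13 (1R,2E,4R,7S,8S,10R,11Z)-7,8-epoxy-4-hydroxycembra-2,11-dien-20,10-olide
Conditions: enantiomer of the D-fructose-derived Shi ketone (0.3 equiv), KHSO5 (as 2KHSO5·KHSO4·K2SO4), K2CO3, Bu4NHSO4, MeCN–CH2(OMe)2–aq. Na2B4O7 buffer, 0 °C
Reagents that add atoms: potassium peroxymonosulfate, [K+].OOS(=O)(=O)[O-]
Why: Shi asymmetric epoxidation: the chiral dioxirane takes the only electron-rich trisubstituted alkene, C7=C8, since C11=C12 is conjugated to the lactone and C2=C3 is disubstituted, hindered and deactivated by the allylic hydroxyl. The spiro transition state of the L-series ketone is expected to give the S,S-epoxide of this E-trisubstituted alkene, which fixes C8 as S by reagent control.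

Step 8
Reactants: 13 (1R,2E,4R,7S,8S,10R,11Z)-7,8-epoxy-4-hydroxycembra-2,11-dien-20,10-olide
Product: 14 (1S,2E,4R,7S,8S,10R,11Z)-7,8-epoxy-1,4-dihydroxycembra-2,11-dien-20,10-olide
Conditions: SeO2 (0.5 equiv), t-BuOOH (3 equiv), CH2Cl2, rt
Reagents that add atoms: tert-butyl hydroperoxide, CC(C)(C)OO
Why: Riley-type allylic hydroxylation with catalytic SeO2: C2=C3 is the only alkene left that can undergo the ene reaction, and C1–H is its only allylic hydrogen. The suprafacial ene reaction (Se to C3) and the suprafacial [2,3]-shift through the E-forming envelope return the 2E alkene and place oxygen on the face of C1 that lost hydrogen, that is with retention (1S).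

Step 9
Reactants: 14 (1S,2E,4R,7S,8S,10R,11Z)-7,8-epoxy-1,4-dihydroxycembra-2,11-dien-20,10-olide
Product: 15 (1S,2E,4R,7R,8S,10R,11Z)-1,4,8-trihydroxy-7-(phenylselanyl)cembra-2,11-dien-20,10-olide
Conditions: (PhSe)2, NaBH4, EtOH, 0 → 50 °C
Reagents that add atoms: diphenyl diselenide, c1ccccc1[Se][Se]c1ccccc1
Why: Selenolate opening of the epoxide, the first stage of the organoselenium epoxide-to-allylic-alcohol transposition: SN2 attack with inversion at the less substituted C7 leaves the C8–O bond and 8S untouched. The weakly basic borate-bound selenolate is chosen to spare the butenolide.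

Step 10
Reactants: 15 (1S,2E,4R,7R,8S,10R,11Z)-1,4,8-trihydroxy-7-(phenylselanyl)cembra-2,11-dien-20,10-olide
Product: 17 (1S,2E,4R,6E,8S,10R,11Z)-1,4,8-trihydroxycembra-2,6,11-trien-20,10-olide, via selenoxide 16 (not isolated)
Conditions: 30% H2O2, pyridine, THF, 0 °C → rt
Reagents that add atoms: none
Why: Selenide oxidation and selenoxide syn-elimination: C8 carries no hydrogen, so elimination can only run towards C6 and should give the E alkene next to the tertiary C8 alcohol. No stereocentre is touched, and pyridine keeps the medium from turning acidic.

## Compound list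

1 | geranylgeraniol, (2E,6E,10E)-3,7,11,15-tetramethylhexadeca-2,6,10,14-tetraen-1-ol | CC(C)=CCC/C(C)=C/CC/C(C)=C/CC/C(C)=C/CO | starting material
2 | geranylgeranyl chloride, (2E,6E,10E)-1-chloro-3,7,11,15-tetramethylhexadeca-2,6,10,14-tetraene | CC(C)=CCC/C(C)=C/CC/C(C)=C/CC/C(C)=C/CCl | intermediate
3 | tris(tetrabutylammonium) hydrogen diphosphate | CCCC[N+](CCCC)(CCCC)CCCC.CCCC[N+](CCCC)(CCCC)CCCC.CCCC[N+](CCCC)(CCCC)CCCC.OP(=O)([O-])OP(=O)([O-])[O-] | starting material
4 | (2E,6E,10E)-geranylgeranyl diphosphate, trisammonium salt | CC(C)=CCC/C(C)=C/CC/C(C)=C/CC/C(C)=C/COP(=O)([O-])OP(=O)([O-])[O-].[NH4+].[NH4+].[NH4+] | intermediate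
5 | (1R,2E,4R,7E,11E)-cembra-2,7,11-trien-4-ol | CC(C)[C@@H]1/C=C/[C@](C)(O)CC/C=C(C)/CC/C=C(C)/CC1 | intermediate
6 | (1R,2E,4R,7E,10R,11E)-cembra-2,7,11-triene-4,10-diol | CC(C)[C@@H]1/C=C/[C@](C)(O)CC/C=C(C)/C[C@@H](O)/C=C(C)/CC1 | intermediate
7 | C20-lithio derivative of 6 as the dilithium 4,10-dialkoxide | CC(C)[C@@H]1/C=C/[C@](C)(O[Li])CC/C=C(C)/C[C@@H](O[Li])/C=C(C[Li])/CC1 | intermediate
8 | C20 dimethyl boronate of 6 as the dilithium 4,10-dialkoxide | CC(C)[C@@H]1/C=C/[C@](C)(O[Li])CC/C=C(C)/C[C@@H](O[Li])/C=C(CB(OC)OC)/CC1 | intermediate
9 | (1R,2E,4R,7E,10R,11Z)-cembra-2,7,11-triene-4,10,20-triol | CC(C)[C@@H]1/C=C/[C@](C)(O)CC/C=C(C)/C[C@@H](O)/C=C(CO)/CC1 | intermediate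
10 | (1R,2E,4R,7E,10R,11Z)-4,10-dihydroxycembra-2,7,11-trien-20-al | CC(C)[C@@H]1/C=C/[C@](C)(O)CC/C=C(C)/C[C@@H](O)/C=C(C=O)/CC1 | intermediate
11 | (1R,2E,4R,7E,10R)-10,20-epoxycembra-2,7,11-triene-4,20-diol (lactol, both C20 epimers) | CC(C)[C@@H]1/C=C/[C@](C)(O)CC/C=C(C)/C[C@@H]2C=C(CC1)C(O)O2 | intermediate
12 | (1R,2E,4R,7E,10R,11Z)-4-hydroxycembra-2,7,11-trien-20,10-olide | CC(C)[C@@H]1/C=C/[C@](C)(O)CC/C=C(C)/C[C@@H]2C=C(CC1)C(=O)O2 | intermediate
13 | (1R,2E,4R,7S,8S,10R,11Z)-7,8-epoxy-4-hydroxycembra-2,11-dien-20,10-olide | CC(C)[C@@H]1/C=C/[C@](C)(O)CC[C@H]3[C@@](C)(O3)C[C@@H]2C=C(CC1)C(=O)O2 | intermediate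
14 | (1S,2E,4R,7S,8S,10R,11Z)-7,8-epoxy-1,4-dihydroxycembra-2,11-dien-20,10-olide | CC(C)[C@]1(O)/C=C/[C@](C)(O)CC[C@H]3[C@@](C)(O3)C[C@@H]2C=C(CC1)C(=O)O2 | intermediate
15 | (1S,2E,4R,7R,8S,10R,11Z)-1,4,8-trihydroxy-7-(phenylselanyl)cembra-2,11-dien-20,10-olide | CC(C)[C@]1(O)/C=C/[C@](C)(O)CC[C@@H]([Se]c3ccccc3)[C@@](C)(O)C[C@@H]2C=C(CC1)C(=O)O2 | intermediate
16 | selenoxide of 15, (1S,2E,4R,7R,8S,10R,11Z)-1,4,8-trihydroxy-7-(phenylseleninyl)cembra-2,11-dien-20,10-olide (both configurations at Se) | CC(C)[C@]1(O)/C=C/[C@](C)(O)CC[C@@H]([Se](=O)c3ccccc3)[C@@](C)(O)C[C@@H]2C=C(CC1)C(=O)O2 | intermediate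
17 | (1S,2E,4R,6E,8S,10R,11Z)-1,4,8-trihydroxycembra-2,6,11-trien-20,10-olide | CC(C)[C@]1(O)/C=C/[C@](C)(O)C/C=C/[C@@](C)(O)C[C@@H]2C=C(CC1)C(=O)O2 | target

## Step count and least certain steps

Total: 10 steps. Longest linear sequence: 10 steps (1 → 17); the route is linear, and 3 is the only other purchased building block.

Step 3 (key step, Proposed new method). The most likely failure is that the chain is folded the wrong way in the active site, giving the wrong configuration at C1 or C4, or that the cation loses a proton early to give cembrene-type hydrocarbons. The enzyme for this stereoisomer has not been described. Fallback with known chemistry, from 1 back to 5: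
- 1 would be oxidised with MnO2 to geranylgeranial F1 and by Pinnick oxidation (NaClO2, NaH2PO4, 2-methyl-2-butene) to geranylgeranoic acid F2.
- F2 would be converted with oxalyl chloride into geranylgeranoyl chloride F3 and cyclised with SnCl4 in CH2Cl2 at −78 °C. This Lewis-acid acyl-cation/alkene macrocyclisation closes the same C1–C2 bond and would give racemic 15-chlorocembra-3,7,11-trien-2-one F4.
- Bu3SnH with AIBN would remove the tertiary chloride to give cembra-3,7,11-trien-2-one F5. Weitz–Scheffer epoxidation (H2O2, NaOH, MeOH) would give 3,4-epoxycembra-7,11-dien-2-one F6.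
- Wharton transposition (N2H4·H2O, AcOH, MeOH) would give cembra-2,7,11-trien-4-ol as its stereoisomer mixture F7. Compound 5 would be obtained from it by chromatographic separation of the C4 epimers and resolution on a chiral stationary phase.

This costs seven steps and a resolution, but uses no unknown catalyst.

Step 5. The C10 alkoxide is also homoallylic to C7=C8, so metalation can be delivered to C19 as well as to C20; borylation at the inner allyl terminus C11 is the second risk. Fallback, from 6 back to 9: the C20 hydroxyl would be introduced by an enzyme instead of a base, by screening the P450 variant panel of step 4 and related terpene hydroxylases on 6 for allylic methyl hydroxylation. This reaction is common in terpene tailoring but has no precedent on a cembrane; it makes no new compound.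

Step 8. The ene reaction may fail at a hindered trans-disubstituted alkene that is deactivated by its allylic hydroxyl, and selenous acid may promote transannular opening of the epoxide by the C4 hydroxyl. Fallback, from 12 back to 14: the tertiary allylic C1–H would be hydroxylated enzymatically on 12 (hydrogen abstraction and rebound, hence retention) to give (1S,2E,4R,7E,10R,11Z)-1,4-dihydroxycembra-2,7,11-trien-20,10-olide F8. F8 would then be epoxidised under the conditions of step 7 to rejoin the route at 14. No such hydroxylase is characterised, so this is a screening task held in reserve.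

Step 4. Oxidation may go to C9 or C13, or to the C7=C8 bond, instead of C10, or the C10 face may be poorly controlled; the known variants were developed on a substrate of the other C1 series. Fallback, from 5 back to 6: a variant that reaches C10 without face control would be accepted. The mixture of 6 and its epimer (1R,2E,4R,7E,10S,11E)-cembra-2,7,11-triene-4,10-diol F9 would be oxidised with MnO2 to (1R,2E,4R,7E,11E)-4-hydroxycembra-2,7,11-trien-10-one F10. CBS reduction of F10 with the (S)-2-methyl oxazaborolidine and catecholborane, in which the alkenyl branch acts as the large group, would set 10R by reagent control and return 6.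

Step 9. Conjugate addition of the selenolate to the butenolide and base-induced loss of the C10 configuration are the likely failures. Fallback, from 14 to 17, with the lactone taken out of the way:
- 14 would be reduced with i-Bu2AlH (CH2Cl2, −78 → 0 °C) to (1S,2E,4R,7S,8S,10R,11Z)-7,8-epoxycembra-2,11-diene-1,4,10,20-tetraol F11.
- F11 would be opened as in step 9 to (1S,2E,4R,7R,8S,10R,11Z)-7-(phenylselanyl)cembra-2,11-diene-1,4,8,10,20-pentaol F12.
- Oxidation and elimination as in step 10 would give (1S,2E,4R,6E,8S,10R,11Z)-cembra-2,6,11-triene-1,4,8,10,20-pentaol F13.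
- F13 would be relactonised with TEMPO and PhI(OAc)2 as in step 6 to give 17.

## Further compounds

F1 | step 3 | geranylgeranial, (2E,6E,10E)-3,7,11,15-tetramethylhexadeca-2,6,10,14-tetraenal | CC(C)=CCC/C(C)=C/CC/C(C)=C/CC/C(C)=C/C=O
F2 | step 3 | geranylgeranoic acid, (2E,6E,10E)-3,7,11,15-tetramethylhexadeca-2,6,10,14-tetraenoic acid | CC(C)=CCC/C(C)=C/CC/C(C)=C/CC/C(C)=C/C(=O)O
F3 | step 3 | geranylgeranoyl chloride | CC(C)=CCC/C(C)=C/CC/C(C)=C/CC/C(C)=C/C(=O)Cl
F4 | step 3 | (3E,7E,11E)-15-chlorocembra-3,7,11-trien-2-one, racemic at C1 | CC(C)(Cl)C1CC/C(C)=C/CC/C(C)=C/CC/C(C)=C/C1=O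
F5 | step 3 | (3E,7E,11E)-cembra-3,7,11-trien-2-one, racemic at C1 | CC(C)C1CC/C(C)=C/CC/C(C)=C/CC/C(C)=C/C1=O
F6 | step 3 | (7E,11E)-3,4-epoxycembra-7,11-dien-2-one, racemic, mixture of diastereomers | CC(C)C1CC/C(C)=C/CC/C(C)=C/CCC2(C)OC2C1=O
F7 | step 3 | (2E,7E,11E)-cembra-2,7,11-trien-4-ol, mixture of the stereoisomers at C1 and C4 | CC(C)C1/C=C/C(C)(O)CC/C=C(C)/CC/C=C(C)/CC1
F0 | step 5 | none | none
F8 | step 8 | (1S,2E,4R,7E,10R,11Z)-1,4-dihydroxycembra-2,7,11-trien-20,10-olide | CC(C)[C@]1(O)/C=C/[C@](C)(O)CC/C=C(C)/C[C@@H]2C=C(CC1)C(=O)O2
F9 | step 4 | (1R,2E,4R,7E,10S,11E)-cembra-2,7,11-triene-4,10-diol | CC(C)[C@@H]1/C=C/[C@](C)(O)CC/C=C(C)/C[C@H](O)/C=C(C)/CC1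
F10 | step 4 | (1R,2E,4R,7E,11E)-4-hydroxycembra-2,7,11-trien-10-one | CC(C)[C@@H]1/C=C/[C@](C)(O)CC/C=C(C)/CC(=O)/C=C(C)/CC1
F11 | step 9 | (1S,2E,4R,7S,8S,10R,11Z)-7,8-epoxycembra-2,11-diene-1,4,10,20-tetraol | CC(C)[C@]1(O)/C=C/[C@](C)(O)CC[C@H]3[C@@](C)(O3)C[C@@H](O)/C=C(CO)/CC1
F12 | step 9 | (1S,2E,4R,7R,8S,10R,11Z)-7-(phenylselanyl)cembra-2,11-diene-1,4,8,10,20-pentaol | CC(C)[C@]1(O)/C=C/[C@](C)(O)CC[C@@H]([Se]c3ccccc3)[C@@](C)(O)C[C@@H](O)/C=C(CO)/CC1
F13 | step 9 | (1S,2E,4R,6E,8S,10R,11Z)-cembra-2,6,11-triene-1,4,8,10,20-pentaol | CC(C)[C@]1(O)/C=C/[C@](C)(O)C/C=C/[C@@](C)(O)C[C@@H](O)/C=C(CO)/CC1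
A1 | alternative 1 | S-configured secondary allylic N,N-diisopropylcarbamate of the C1–C10 fragment (C4 and C8 as triethylsilyl ethers, C10 as tert-butyldimethylsilyl ether) | CC(C)[C@H](OC(=O)N(C(C)C)C(C)C)/C=C/[C@](C)(O[Si](CC)(CC)CC)C/C=C/[C@@](C)(O[Si](CC)(CC)CC)CCO[Si](C)(C)C(C)(C)C
A2 | alternative 1 | trimethyl[4-(4,4,5,5-tetramethyl-1,3,2-dioxaborolan-2-yl)but-1-yn-1-yl]silane (C11–C14 fragment) | C[Si](C)(C)C#CCCB1OC(C)(C)C(C)(C)O1
A3 | alternative 1 | acyclic C1–C14 tertiary allylic alcohol with C1, C4 and C8 configured as in the target | CC(C)[C@](CCC#C[Si](C)(C)C)(O)/C=C/[C@](C)(O[Si](CC)(CC)CC)C/C=C/[C@@](C)(O[Si](CC)(CC)CC)CCO[Si](C)(C)C(C)(C)C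
A4 | alternative 2 | furanophane of the target skeleton with the furan on C10, C11, C12 and C20 and trimethylsilyl on C20 (1,4,8-triol) | CC(C)[C@]1(O)/C=C/[C@](C)(O)C/C=C/[C@@](C)(O)Cc2cc(CC1)c([Si](C)(C)C)o2
A5 | alternative 2 | γ-hydroxybutenolide of the target skeleton (C10 hemiketal, both epimers) | CC(C)[C@]1(O)/C=C/[C@](C)(O)C/C=C/[C@@](C)(O)CC2(O)C=C(CC1)C(=O)O2
A6 | alternative 3 | 15-membered cyclic sulfone with sulfur between C2 and C3, silyl-protected 6E-en-11-yne | CC(C)[C@]1(O[Si](CC)(CC)CC)CS(=O)(=O)C[C@](C)(O[Si](CC)(CC)CC)C/C=C/[C@@](C)(O[Si](CC)(CC)CC)C[C@@H](O[Si](C)(C)C(C)(C)C)C#CCC1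
A7 | alternative 3 | 14-membered (2E,6E)-dien-11-yne with all four stereocentres, silyl-protected | CC(C)[C@]1(O[Si](CC)(CC)CC)/C=C/[C@](C)(O[Si](CC)(CC)CC)C/C=C/[C@@](C)(O[Si](CC)(CC)CC)C[C@@H](O[Si](C)(C)C(C)(C)C)C#CCC1
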